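**Plan**

1. Atoms are numbered 1–27 along the target SMILES (C1 methyl, C2, C3, N4, C5–C17, O18, O19, C20–C24, O25, C26, O27). Cuts, in order: lactone O19–C17 with the C12=C13 alkene (back to a C20 carbinol, a C17 ester and a C12 ketone); C20–C14; C13–C14 and C8–C9; N4–C3 and C21–C26; C23–C24, C14–C15 and C6–C7.
2. Enabling feature: in the cyclopentane C21–C22–C23–C14–C20, C20 is a carbinol carbon (it bears O19) and C14 is quaternary and beta to C12. Written as a C20 aldehyde and a C12(=O)–C13=C14 enone, a ketyl at C20 can add to C14; this closes the cyclopentane and the 2-azabicyclo[3.2.1]octane (C21, N4, C5, C6, C23, C22, bridged by C20–C14).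
3. Forward order of rings: piperidine (bought as a 4-oxopipecolate), pyrrolidine (aldol at C21, then N4–C3 alkylation), cyclopentenone joined at C8–C9, seven-membered ring (C13–C14 aldol, dehydration), cyclopentane (key step), lactone.
4. Stereochemistry: C2 comes from methyl (R)-3-hydroxy-2-methylpropanoate. C21 of the (R)-pipecolate directs C6 (trans) and is then rebuilt as the quaternary centre anti to the C6 substituent. The axial C20 group of the indolizidine directs C23, a chiral copper hydride catalyst sets C9, and the key step sets C14 and C20.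

Key step: step 18

Remark: the C26 carbinol centre (compounds 11–30), C13 and C14 of 22, and C13 of 26 and 27 are not controlled; they are drawn without configuration because each later becomes an sp2 carbon.
Remark: compounds 1, 4 and 6 are taken as commercial; the p-tol-BINAP enantiomer in step 14 is the one that gives (S)-3-alkylcyclopentanones, to be confirmed on 3-butylcyclopent-2-enone.

**Route**

Step 1
Reactants: 1 methyl (R)-3-hydroxy-2-methylpropanoate
Product: 2 methyl (S)-3-bromo-2-methylpropanoate
Conditions: CBr4, PPh3, CH2Cl2, 0 °C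
Reagents that add atoms: carbon tetrabromide, BrC(Br)(Br)Br
Why: Appel bromination of the primary alcohol; the C2 stereocentre is not involved (the descriptor changes only because bromine changes the priorities).

Step 2
Reactants: 2 methyl (S)-3-bromo-2-methylpropanoate
Product: 3 (S)-3-bromo-2-methylpropanal
Conditions: iBu2AlH, CH2Cl2, −78 °C; aqueous potassium sodium tartrate; used at once
Reagents that add atoms: none
Why: Partial reduction of the ester through the stable aluminium hemiacetal; low temperature and immediate use should protect the enolisable C2 centre.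

Step 3
Reactants: 4 cyclopentane-1,3-dione
Product: 5 3-iodocyclopent-2-en-1-one
Conditions: PPh3, I2, Et3N, MeCN, rt
Reagents that add atoms: iodine, II
Why: Deoxy-iodination of the vinylogous acid through its oxyphosphonium salt gives the beta-iodo enone.

Step 4
Reactants: 6 1-tert-butyl 2-methyl (R)-4-oxopiperidine-1,2-dicarboxylate
Product: 7 enol triflate (C23–OTf, C23=C6)
Conditions: LiN(SiMe3)2, THF, −78 °C; PhNTf2, −78 to 0 °C
Reagents that add atoms: N-phenylbis(trifluoromethanesulfonimide), O=S(=O)(N(c1ccccc1)S(=O)(=O)C(F)(F)F)C(F)(F)F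
Why: Kinetic enolisation of the 4-piperidone toward C6 (the side remote from the axial C21 ester) and O-triflation; the ketone alpha-protons are far more acidic than C21–H, so C21 should stay intact.

Step 5
Reactants: 7 enol triflate
Product: 9 4-acetyl enone, via ethoxydiene 8 (not isolated)
Conditions: tributyl(1-ethoxyvinyl)stannane, Pd(PPh3)4, LiCl, THF, reflux; then 1 M HCl, rt
Reagents that add atoms: tributyl(1-ethoxyvinyl)stannane, CCOC(=C)[Sn](CCCC)(CCCC)CCCC; water, O
Why: Stille coupling with an acetyl-anion equivalent, then mild hydrolysis of the enol ether to the methyl ketone (the Boc group tolerates dilute acid at rt).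

Step 6
Reactants: 9 4-acetyl enone
Product: 10 2,5-trans vinyl piperidine silyl enol ether
Conditions: vinylMgBr, CuBr·SMe2 (20 mol%), TBSCl, HMPA, THF, −78 °C
Reagents that add atoms: vinylmagnesium bromide, C=C[Mg]Br; tert-butyldimethylsilyl chloride, CC(C)(C)[Si](C)(C)Cl
Why: Copper-catalysed conjugate addition with in situ O-silylation; the Boc group holds the C21 ester axial and the vinyl group should enter C6 axially on the opposite face (chair-like transition state), giving the 2,5-trans piperidine and a regiodefined C23=C14 silyl enol ether.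

Step 7
Reactants: 10 silyl enol ether; 3 (S)-3-bromo-2-methylpropanal
Product: 11 aldol adduct with quaternary C21
Conditions: LiN(iPr)2, THF, −78 °C; then 3; AcOH quench at −78 °C
Reagents that add atoms: none
Why: Aldol addition of the alpha-amino ester enolate; allylic 1,3-strain from the exocyclic silyl enol ether keeps the C6 vinyl group axial, and allylic strain with the Boc group should send the aldehyde to the axial face of C21 anti to that vinyl group, so the ester (future C20) ends cis to C7.

Step 8
Reactants: 11 aldol adduct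
Product: 12 diol
Conditions: LiBH4, MeOH (1 equiv), THF, 0 °C to rt
Reagents that add atoms: none
Why: Borohydride reduction of the hindered methyl ester to the primary alcohol; the carbamate, the silyl enol ether and the primary bromide should survive.

Step 9
Reactants: 12 diol
Product: 15 indolizidine silyl enol ether, via silyl carbamate 13 (not isolated), via amino bromide 14 (not isolated)
Conditions: TBSOTf, 2,6-lutidine, CH2Cl2, 0 °C to rt; MeOH; then iPr2NEt, MeCN, 60 °C
Reagents that add atoms: tert-butyldimethylsilyl triflate, CC(C)(C)[Si](C)(C)OS(=O)(=O)C(F)(F)F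
Why: The silyl triflate silylates both hydroxyls and turns the Boc carbamate into a silyl carbamate (loss of isobutene); methanolysis and decarboxylation free the secondary amine, which closes the pyrrolidine by 5-exo-tet N-alkylation with the primary bromide, touching no stereocentre.

Step 10
Reactants: 15 indolizidine silyl enol ether
Product: 16 hydroxymethyl methyl ketone
Conditions: 37% aq. HCHO, Yb(OTf)3 (20 mol%), THF, rt to 40 °C
Reagents that add atoms: formaldehyde, C=O
Why: Aqueous Mukaiyama aldol (hydroxymethylation) creates quaternary C23; in the trans-fused indolizidine the C20 CH2OTBS group is axial and blocks the syn-axial face, so formaldehyde should attack equatorially, placing C24 trans to C20 and C7 and the acetyl group (C14) axial and cis to both.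

Step 11
Reactants: 16 hydroxymethyl methyl ketone
Product: 17 TBDPS ether
Conditions: TBDPSCl, imidazole, DMF, rt
Reagents that add atoms: tert-butyldiphenylsilyl chloride, CC(C)(C)[Si](Cl)(c1ccccc1)c1ccccc1
Why: Silylation of the primary neopentyl alcohol with the one silyl group meant to last to the final step.

Step 12
Reactants: 17 TBDPS ether
Product: 18 gamma-keto ester
Conditions: LiN(iPr)2, THF, −78 °C; methyl bromoacetate, DMPU, −78 to −40 °C
Reagents that add atoms: methyl bromoacetate, COC(=O)CBr
Why: Enolate alkylation; only the CH3 side of the ketone is enolisable because C23 is quaternary, so the C15–C17 propanoate arm is installed regioselectively, and low temperature should keep the hindered amine from being quaternised.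

Step 13
Reactants: 18 gamma-keto ester; 5 3-iodocyclopent-2-en-1-one
Product: 20 3-alkylcyclopent-2-enone, via alkylborane 19 (not isolated)
Conditions: 9-BBN, THF, rt; then 5, PdCl2(dppf), AsPh3, Cs2CO3, DMF–H2O, rt
Reagents that add atoms: none
Why: Anti-Markovnikov hydroboration of the vinyl group (faster than reduction of the hindered ketone), then B-alkyl Suzuki–Miyaura coupling with the beta-iodo enone forms C8–C9.

Step 14
Reactants: 20 3-alkylcyclopent-2-enone
Product: 22 tetracyclic beta-hydroxy ketone, via silyl enol ether 21 (not isolated)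
Conditions: CuCl (5 mol%), NaOtBu (5 mol%), p-tol-BINAP (5 mol%), Ph2SiH2, PhMe, 0 °C; then TiCl4, CH2Cl2, −78 °C
Reagents that add atoms: none
Why: Asymmetric copper hydride conjugate reduction sets C9 by catalyst control and gives the regiodefined C12–C13 silyl enol ether, whose intramolecular Mukaiyama aldol addition to the TiCl4-activated C14 ketone closes the seven-membered ring; the new C13 and C14 centres are removed in step 15.

Step 15
Reactants: 22 beta-hydroxy ketone
Product: 23 tetracyclic enone (C20–OTBS)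
Conditions: SOCl2, pyridine, CH2Cl2, 0 °C
Reagents that add atoms: none
Why: Dehydration of the tertiary alcohol through its chlorosulfite, with loss of the acidic C13–H, should give the conjugated tetrasubstituted C13=C14 enone.

Step 16
Reactants: 23 tetracyclic enone
Product: 24 C20 primary alcohol
Conditions: HF·pyridine, pyridine, THF, 0 °C
Reagents that add atoms: none
Why: Buffered fluoride cleaves the primary TBS ether faster than the hindered secondary TBS ether at C26 and the TBDPS ether at C24.

Step 17
Reactants: 24 C20 primary alcohol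
Product: 25 tetracyclic formyl enone
Conditions: DMP (triacetoxyperiodinane), CH2Cl2, 0 °C to rt
Reagents that add atoms: none
Why: Periodinane oxidation of the neopentyl primary alcohol to the non-enolisable aldehyde under neutral conditions that tolerate the tertiary amine and the enone.

Step 18
Reactants: 25 tetracyclic formyl enone
Product: 26 pentacyclic C20 alcohol C12 ketone
Conditions: SmI2 (2.5 equiv), HMPA, t-BuOH, THF, −78 °C; aqueous NH4Cl at −78 °C
Reagents that add atoms: none
Why: SmI2 transfers one electron to the aldehyde (or the enone; both radical anions lead to the same bond), the ketyl carbon C20 adds to the enone beta-carbon C14, and a second electron gives the samarium enolate at C12–C13, which t-BuOH protonates. This is the known SmI2 ketyl–olefin reductive cyclisation of an aldehyde onto an enone. The cyclopentane C21–C22–C23–C14–C20 closes 5-exo-trig and completes the 2-azabicyclo[3.2.1]octane. C14 can be reached only on the face held over C21, because C13 and C23 are tied in the seven-membered ring and the formyl group and C14 sit 1,3-diaxial on the piperidine; at C20 the samarium-bound oxygen should turn away from C13 (cis to the propanoate arm), and the C13 configuration from protonation does not matter. The step needs cyclisation to outrun reductive C21–N4 cleavage and pinacol coupling: the aldehyde is non-enolisable and preorganised for fast 5-exo closure, and C26 is carried as a silyl ether, so no alpha-amino ketone is exposed to the reagent.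

Step 19
Reactants: 26 pentacyclic hydroxy ester
Product: 27 lactone ketone
Conditions: CSA (1.2 equiv), PhMe, 60 °C
Reagents that add atoms: none
Why: Acid-catalysed transesterification; the C20 hydroxyl is cis to the propanoate arm on C14, so the delta-lactone O19–C17 should close with loss of methanol.

Step 20
Reactants: 27 lactone ketone
Product: 28 C12=C13 enol triflate
Conditions: KN(SiMe3)2 (0.95 equiv), THF, −78 to 0 °C, then −78 °C; PhNTf2
Reagents that add atoms: N-phenylbis(trifluoromethanesulfonimide), O=S(=O)(N(c1ccccc1)S(=O)(=O)C(F)(F)F)C(F)(F)F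
Why: Equilibrating enolisation with a slight deficit of base should favour the more substituted C12–C13 potassium enolate (the lactone alpha-protons are less acidic), which is O-triflated.

Step 21
Reactants: 28 enol triflate
Product: 29 C12=C13 alkene
Conditions: Pd(OAc)2, PPh3, HCO2H, Bu3N, DMF, 60 °C
Reagents that add atoms: none
Why: Palladium-catalysed formate reduction of the enol triflate (oxidative addition to zerovalent palladium, formate exchange, decarboxylation, reductive elimination) replaces OTf by H without moving the alkene.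

Step 22
Reactants: 29 alkene
Product: 30 C26 alcohol
Conditions: HF·pyridine, THF, rt
Reagents that add atoms: none
Why: Acidic fluoride should cleave the secondary TBS ether while the more acid-stable primary TBDPS ether remains.

Step 23
Reactants: 30 C26 alcohol
Product: 31 C26 ketone
Conditions: DMP (triacetoxyperiodinane), CH2Cl2, 0 °C
Reagents that add atoms: none
Why: Neutral periodinane oxidation gives the alpha-amino ketone without enolising C2.

Step 24
Reactants: 31 C26 ketone
Product: 32 target
Conditions: Bu4NF, AcOH, THF, 0 °C to rt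
Reagents that add atoms: none
Why: Acetic-acid-buffered fluoride removes the TBDPS ether under conditions mild enough to keep the epimerisable C2 centre.

**Compound list**

1 | methyl (R)-3-hydroxy-2-methylpropanoate | C[C@H](CO)C(=O)OC | starting material
2 | methyl (S)-3-bromo-2-methylpropanoate | C[C@H](CBr)C(=O)OC | intermediate
3 | (S)-3-bromo-2-methylpropanal | C[C@H](CBr)C=O | intermediate
4 | cyclopentane-1,3-dione | O=C1CCC(=O)C1 | starting material
5 | 3-iodocyclopent-2-en-1-one | O=C1C=C(I)CC1 | intermediate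
6 | 1-tert-butyl 2-methyl (R)-4-oxopiperidine-1,2-dicarboxylate | COC(=O)[C@H]1CC(=O)CCN1C(=O)OC(C)(C)C | starting material
7 | 1-tert-butyl 2-methyl (R)-4-(trifluoromethylsulfonyloxy)-3,6-dihydro-2H-pyridine-1,2-dicarboxylate | COC(=O)[C@H]1CC(OS(=O)(=O)C(F)(F)F)=CCN1C(=O)OC(C)(C)C | intermediate
8 | 1-tert-butyl 2-methyl (R)-4-(1-ethoxyvinyl)-3,6-dihydro-2H-pyridine-1,2-dicarboxylate | COC(=O)[C@H]1CC(C(=C)OCC)=CCN1C(=O)OC(C)(C)C | intermediate
9 | 1-tert-butyl 2-methyl (R)-4-acetyl-3,6-dihydro-2H-pyridine-1,2-dicarboxylate | COC(=O)[C@H]1CC(C(C)=O)=CCN1C(=O)OC(C)(C)C | intermediate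
10 | N-Boc piperidine with C21 methyl ester and C6 vinyl trans, exocyclic C23=C14(OTBS)CH3 | COC(=O)[C@H]1CC(=C(C)O[Si](C)(C)C(C)(C)C)[C@H](C=C)CN1C(=O)OC(C)(C)C | intermediate
11 | aldol adduct: quaternary C21 with CO2Me cis to the C6 vinyl and the 3-bromo-1-hydroxy-2-methylpropyl chain trans | BrC[C@@H](C)C(O)[C@@]1(C(=O)OC)CC(=C(C)O[Si](C)(C)C(C)(C)C)[C@H](C=C)CN1C(=O)OC(C)(C)C | intermediate
12 | diol: C20 CH2OH and C26 carbinol, N-Boc, silyl enol ether | BrC[C@@H](C)C(O)[C@@]1(CO)CC(=C(C)O[Si](C)(C)C(C)(C)C)[C@H](C=C)CN1C(=O)OC(C)(C)C | intermediate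
13 | bis-TBS ether with N-CO2TBS silyl carbamate | BrC[C@@H](C)C(O[Si](C)(C)C(C)(C)C)[C@@]1(CO[Si](C)(C)C(C)(C)C)CC(=C(C)O[Si](C)(C)C(C)(C)C)[C@H](C=C)CN1C(=O)O[Si](C)(C)C(C)(C)C | intermediate
14 | bis-TBS ether secondary amine with primary bromide | BrC[C@@H](C)C(O[Si](C)(C)C(C)(C)C)[C@@]1(CO[Si](C)(C)C(C)(C)C)CC(=C(C)O[Si](C)(C)C(C)(C)C)[C@H](C=C)CN1 | intermediate
15 | indolizidine: C2 methyl, C26 OTBS, C21 CH2OTBS, C6 vinyl, C23=C14(OTBS)CH3 | C[C@@H]1CN2C[C@@H](C=C)C(=C(C)O[Si](C)(C)C(C)(C)C)C[C@]2(CO[Si](C)(C)C(C)(C)C)C1O[Si](C)(C)C(C)(C)C | intermediate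
16 | indolizidine with quaternary C23 bearing acetyl (cis to C7 and C20) and CH2OH | C[C@@H]1CN2C[C@@H](C=C)[C@@](CO)(C(C)=O)C[C@]2(CO[Si](C)(C)C(C)(C)C)C1O[Si](C)(C)C(C)(C)C | intermediate
17 | C24 TBDPS ether of 16 | C[C@@H]1CN2C[C@@H](C=C)[C@@](CO[Si](c3ccccc3)(c3ccccc3)C(C)(C)C)(C(C)=O)C[C@]2(CO[Si](C)(C)C(C)(C)C)C1O[Si](C)(C)C(C)(C)C | intermediate
18 | gamma-keto ester: C14 ketone with methyl propanoate arm | C[C@@H]1CN2C[C@@H](C=C)[C@@](CO[Si](c3ccccc3)(c3ccccc3)C(C)(C)C)(C(=O)CCC(=O)OC)C[C@]2(CO[Si](C)(C)C(C)(C)C)C1O[Si](C)(C)C(C)(C)C | intermediate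
19 | C8 alkyl-9-BBN borane | C[C@@H]1CN2C[C@@H](CCB3C4CCCC3CCC4)[C@@](CO[Si](c5ccccc5)(c5ccccc5)C(C)(C)C)(C(=O)CCC(=O)OC)C[C@]2(CO[Si](C)(C)C(C)(C)C)C1O[Si](C)(C)C(C)(C)C | intermediate
20 | 3-alkylcyclopent-2-enone (C9=C13, C12 ketone) linked through C7–C8 | C[C@@H]1CN2C[C@@H](CCC3=CC(=O)CC3)[C@@](CO[Si](c4ccccc4)(c4ccccc4)C(C)(C)C)(C(=O)CCC(=O)OC)C[C@]2(CO[Si](C)(C)C(C)(C)C)C1O[Si](C)(C)C(C)(C)C | intermediate
21 | (9S) diphenylsilyl enol ether, C12(OSiHPh2)=C13 | C[C@@H]1CN2C[C@@H](CC[C@H]3CCC(O[SiH](c4ccccc4)c4ccccc4)=C3)[C@@](CO[Si](c4ccccc4)(c4ccccc4)C(C)(C)C)(C(=O)CCC(=O)OC)C[C@]2(CO[Si](C)(C)C(C)(C)C)C1O[Si](C)(C)C(C)(C)C | intermediate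
22 | tetracyclic beta-hydroxy ketone: seven-membered ring closed, C14 tertiary alcohol, C12 ketone | C[C@@H]1CN2C[C@H]3CC[C@H]4CCC(=O)C4C(O)(CCC(=O)OC)[C@@]3(CO[Si](c5ccccc5)(c5ccccc5)C(C)(C)C)C[C@]2(CO[Si](C)(C)C(C)(C)C)C1O[Si](C)(C)C(C)(C)C | intermediate
23 | tetracyclic enone C12(=O)–C13=C14 with C20 OTBS | C[C@@H]1CN2C[C@H]3CC[C@H]4CCC(=O)C4=C(CCC(=O)OC)[C@@]3(CO[Si](c5ccccc5)(c5ccccc5)C(C)(C)C)C[C@]2(CO[Si](C)(C)C(C)(C)C)C1O[Si](C)(C)C(C)(C)C | intermediate
24 | tetracyclic enone with C20 CH2OH | C[C@@H]1CN2C[C@H]3CC[C@H]4CCC(=O)C4=C(CCC(=O)OC)[C@@]3(CO[Si](c5ccccc5)(c5ccccc5)C(C)(C)C)C[C@]2(CO)C1O[Si](C)(C)C(C)(C)C | intermediate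
25 | tetracyclic formyl enone (C20 aldehyde, C26 OTBS, C24 OTBDPS, methyl ester arm) | C[C@@H]1CN2C[C@H]3CC[C@H]4CCC(=O)C4=C(CCC(=O)OC)[C@@]3(CO[Si](c5ccccc5)(c5ccccc5)C(C)(C)C)C[C@]2(C=O)C1O[Si](C)(C)C(C)(C)C | intermediate
26 | pentacyclic C20 alcohol C12 ketone (cyclopentane closed) | C[C@@H]1CN2C[C@H]3CC[C@H]4CCC(=O)C4[C@@]4(CCC(=O)OC)[C@H](O)[C@@]2(C[C@@]34CO[Si](c5ccccc5)(c5ccccc5)C(C)(C)C)C1O[Si](C)(C)C(C)(C)C | intermediate
27 | hexacyclic delta-lactone C12 ketone | C[C@@H]1CN2C[C@H]3CC[C@H]4CCC(=O)C4[C@@]45CCC(=O)O[C@@H]4[C@@]2(C[C@@]35CO[Si](c6ccccc6)(c6ccccc6)C(C)(C)C)C1O[Si](C)(C)C(C)(C)C | intermediate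
28 | C12 enol triflate (C12=C13) | C[C@@H]1CN2C[C@H]3CC[C@H]4CCC(OS(=O)(=O)C(F)(F)F)=C4[C@@]45CCC(=O)O[C@@H]4[C@@]2(C[C@@]35CO[Si](c6ccccc6)(c6ccccc6)C(C)(C)C)C1O[Si](C)(C)C(C)(C)C | intermediate
29 | C12=C13 alkene, C26 OTBS, C24 OTBDPS | C[C@@H]1CN2C[C@H]3CC[C@H]4CCC=C4[C@@]45CCC(=O)O[C@@H]4[C@@]2(C[C@@]35CO[Si](c6ccccc6)(c6ccccc6)C(C)(C)C)C1O[Si](C)(C)C(C)(C)C | intermediate
30 | C26 alcohol, C24 OTBDPS | C[C@@H]1CN2C[C@H]3CC[C@H]4CCC=C4[C@@]45CCC(=O)O[C@@H]4[C@@]2(C[C@@]35CO[Si](c6ccccc6)(c6ccccc6)C(C)(C)C)C1O | intermediate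
31 | C26 ketone, C24 OTBDPS | C[C@@H]1CN2C[C@H]3CC[C@H]4CCC=C4[C@@]45CCC(=O)O[C@@H]4[C@@]2(C[C@@]35CO[Si](c6ccccc6)(c6ccccc6)C(C)(C)C)C1=O | intermediate
32 | CNP0180795.1 | C[C@@H]1CN2C[C@H]3CC[C@H]4CCC=C4[C@@]45CCC(=O)O[C@@H]4[C@@]2(C[C@@]35CO)C1=O | target

**Totals and risks**

Total step count: 24. Longest linear sequence: 21 steps (steps 4–24, from 6); steps 1–2 and step 3 are side branches.

Steps most likely to fail:

1. Step 14. The addition of the silyl enol ether to the neopentyl-type C14 ketone may be slow or reversible (retro-aldol, protodesilylation to the open ketone), so the seven-membered ring does not close. Fallback, from 20 back to 22: the same copper hydride reduction is run and the silyl enol ether is quenched with NBS to give the alpha-bromo ketone F1. SmI2 in THF at −78 °C then reduces the C13–Br bond to a samarium enolate, which adds to the C14 ketone in a Reformatsky-type cyclisation to give 22.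

2. Step 10. The hindered, tetrasubstituted silyl enol ether may react sluggishly with aqueous formaldehyde, and protodesilylation to the C23–H methyl ketone would lose the regiodefined nucleophile. Fallback, from 15 back to 16: Mukaiyama-type alkylation with trimethyl orthoformate and BF3·OEt2 in CH2Cl2 at −78 °C gives the dimethyl acetal F2. Aqueous oxalic acid hydrolyses it to the keto aldehyde F3, and NaBH4 at −78 °C reduces the aldehyde selectively to 16.

3. Step 20. Enolisation may occur toward C11 instead of C13, which would place the alkene at C11=C12 after reduction. Fallback, from 27 back to 28: TMSOTf and Et3N in CH2Cl2 at rt (equilibrating conditions) give the more substituted trimethylsilyl enol ether F4, which is separated from its regioisomer. CsF and PhNTf2 in DME then convert it into 28.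

Further compounds
F1 | step 14 | alpha-bromo ketone (C13–Br, C12 ketone, 9S) | C[C@@H]1CN2C[C@@H](CC[C@H]3CCC(=O)C3Br)[C@@](CO[Si](c4ccccc4)(c4ccccc4)C(C)(C)C)(C(=O)CCC(=O)OC)C[C@]2(CO[Si](C)(C)C(C)(C)C)C1O[Si](C)(C)C(C)(C)C
F2 | step 10 | C24 dimethyl acetal of the C23 acetyl indolizidine | C[C@@H]1CN2C[C@@H](C=C)[C@@](C(OC)OC)(C(C)=O)C[C@]2(CO[Si](C)(C)C(C)(C)C)C1O[Si](C)(C)C(C)(C)C
F3 | step 10 | C24 aldehyde of the C23 acetyl indolizidine | C[C@@H]1CN2C[C@@H](C=C)[C@@](C=O)(C(C)=O)C[C@]2(CO[Si](C)(C)C(C)(C)C)C1O[Si](C)(C)C(C)(C)C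
F4 | step 20 | C12=C13 trimethylsilyl enol ether of lactone 27 | C[C@@H]1CN2C[C@H]3CC[C@H]4CCC(O[Si](C)(C)C)=C4[C@@]45CCC(=O)O[C@@H]4[C@@]2(C[C@@]35CO[Si](c6ccccc6)(c6ccccc6)C(C)(C)C)C1O[Si](C)(C)C(C)(C)C
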